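The seven-membered ring is cut at C6–C7 (C1 quaternary methyl carbon, C4 isopropyl carbinol, C5 ring-fusion CH, C6 ester carbon, C8=C9 alkene, C10 allylic carbinol). Since C1 is quaternary, a 3-methylbut-2-enoyl ketone at C10 can enolise only toward its γ-methyl carbon C7; as a silyl dienol ether this carbon attacks a C6 aldehyde on C5. One operation closes ring C1–C5–C6–C7–C8–C9–C10 trans-fused to the cyclopentane and sets the C6 carbinol, the C8=C9 alkene and the C10 carbonyl. The precursor is a cyclopentane carbaldehyde with three contiguous stereocentres, the enoyl group on C1 and a C4 hydroxyl that is silylated in the flask.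

Key step: step 10

Remarks
- Numbering: C1–C5 form the five-membered ring and C5–C10 with C1 the seven-membered ring (daucane numbering). Methyls sit on C1 and C8, isopropyl on C4. Bicyclic compounds are named on this skeleton.
- Assumption: 3-(hydroxymethyl)cyclopent-2-en-1-one (1) is taken as a purchasable building block.
- C1 is made by adding methyl to an enone that already carries C10, because methyl addition to 3-methylcyclopent-2-enone would give an achiral gem-dimethyl ketone.
- C6 is carried as a dimethyl acetal and released last; the C4 hydroxyl needs no separate protection.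
- Relative configuration in the target: ring fusion trans, C4–OH cis to the C1 methyl, C6–O cis to H5, C10–OH trans to the C1 methyl.

Step 1
Reactants: 1 3-(hydroxymethyl)cyclopent-2-en-1-one; 2 tert-butyl(chloro)diphenylsilane
Product: 3 3-{[tert-butyl(diphenyl)silyl]oxymethyl}cyclopent-2-en-1-one
Conditions: imidazole, CH2Cl2, 0 °C → rt
Reagents that add atoms: tert-butyl(chloro)diphenylsilane, CC(C)(C)[Si](Cl)(c1ccccc1)c1ccccc1
Why: Imidazole-promoted silylation of a primary allylic alcohol is routine and forms no stereocentre; the bulky silyl ether should shield one ring face in step 3 and is later cleaved by fluoride without touching an acetal.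

Step 2
Reactants: 3 3-{[tert-butyl(diphenyl)silyl]oxymethyl}cyclopent-2-en-1-one; 4 trimethylaluminium; 5 trimethylsilyl trifluoromethanesulfonate
Product: 7 tert-butyl{[(1S)-1-methyl-3-(trimethylsilyloxy)cyclopent-2-en-1-yl]methoxy}diphenylsilane, via aluminium enolate 6 (not isolated)
Conditions: Me3Al (1.5 equiv), copper thiophene-2-carboxylate Cu(O2CC4H3S) (5 mol%), chiral phosphoramidite ligand (2,2'-biphenol backbone, N,N-bis[1-(2-naphthyl)ethyl]amino group; the antipode that gives the S centre; 10 mol%), Et2O, −30 °C; then TMSOTf (2 equiv), −30 → 0 °C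
Reagents that add atoms: trimethylaluminium, C[Al](C)C; trimethylsilyl trifluoromethanesulfonate, C[Si](C)(C)OS(=O)(=O)C(F)(F)F
Why: Copper-catalysed asymmetric conjugate addition of a trialkylaluminium to a β-substituted cyclopentenone creates the quaternary centre C1 with the enone face chosen by the ligand, and O-silylation of the aluminium enolate fixes the enol double bond toward C5, a position that enolisation of the free ketone would not reach selectively.

Step 3
Reactants: 7 tert-butyl{[(1S)-1-methyl-3-(trimethylsilyloxy)cyclopent-2-en-1-yl]methoxy}diphenylsilane; 8 trimethyl orthoformate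
Product: 9 (2S,3S)-3-{[tert-butyl(diphenyl)silyl]oxymethyl}-2-(dimethoxymethyl)-3-methylcyclopentan-1-one
Conditions: HC(OMe)3 (3 equiv), BF3·OEt2 (1.2 equiv), CH2Cl2, −78 °C; NaHCO3 quench at −78 °C
Reagents that add atoms: trimethyl orthoformate, COC(OC)OC
Why: Mukaiyama-type addition of the silyl enol ether to the dimethoxycarbenium ion installs C6 at the aldehyde oxidation level; the electrophile should enter C5 anti to the bulky silyloxymethyl group on C1, placing C6 cis to the C1 methyl, which is also the more stable arrangement.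

Step 4
Reactants: 9 (2S,3S)-3-{[tert-butyl(diphenyl)silyl]oxymethyl}-2-(dimethoxymethyl)-3-methylcyclopentan-1-one; 10 isopropylmagnesium chloride
Product: 11 (1R,2R,3S)-3-{[tert-butyl(diphenyl)silyl]oxymethyl}-2-(dimethoxymethyl)-3-methyl-1-(propan-2-yl)cyclopentan-1-ol
Conditions: iPrMgCl (3 equiv), LaCl3·2LiCl (1 equiv), THF, −20 → 0 °C; aq. NH4Cl
Reagents that add atoms: isopropylmagnesium chloride, CC(C)[Mg]Cl
Why: Lanthanide-assisted Grignard 1,2-addition suppresses enolisation and β-hydride transfer at the hindered ketone, and the isopropyl group should add anti to the adjacent dimethoxymethyl substituent, so that the C4 hydroxyl ends up cis to C6.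

Step 5
Reactants: 11 (1R,2R,3S)-3-{[tert-butyl(diphenyl)silyl]oxymethyl}-2-(dimethoxymethyl)-3-methyl-1-(propan-2-yl)cyclopentan-1-ol
Product: 12 (1R,2R,3S)-2-(dimethoxymethyl)-3-(hydroxymethyl)-3-methyl-1-(propan-2-yl)cyclopentan-1-ol
Conditions: Bu4NF (1.5 equiv), THF, rt
Reagents that add atoms: none
Why: Fluoride-mediated desilylation cleaves only the Si–O bond; the acetal and the tertiary alcohol are inert and no stereocentre is touched.

Step 6
Reactants: 12 (1R,2R,3S)-2-(dimethoxymethyl)-3-(hydroxymethyl)-3-methyl-1-(propan-2-yl)cyclopentan-1-ol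
Product: 13 (1S,2R,3R)-2-(dimethoxymethyl)-3-hydroxy-1-methyl-3-(propan-2-yl)cyclopentane-1-carbaldehyde
Conditions: Dess–Martin periodinane (1.3 equiv), CH2Cl2, 0 °C → rt
Reagents that add atoms: none
Why: Dess–Martin oxidation converts the primary neopentyl alcohol into the non-enolisable C10 aldehyde; the tertiary hydroxyl cannot be oxidised and its trans relationship to C10 rules out lactol formation.

Step 7
Reactants: 13 (1S,2R,3R)-2-(dimethoxymethyl)-3-hydroxy-1-methyl-3-(propan-2-yl)cyclopentane-1-carbaldehyde; 14 (2-methylprop-1-en-1-yl)magnesium bromide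
Product: 15 1-[(1S,2R,3R)-2-(dimethoxymethyl)-3-hydroxy-1-methyl-3-(propan-2-yl)cyclopentyl]-3-methylbut-2-en-1-ol (both epimers at the new carbinol carbon)
Conditions: alkenyl-MgBr (3 equiv), THF, 0 °C → rt; aq. NH4Cl
Reagents that add atoms: (2-methylprop-1-en-1-yl)magnesium bromide, CC(C)=C[Mg]Br
Why: Grignard 1,2-addition to the non-enolisable aldehyde forms the C9–C10 bond after one equivalent has deprotonated the C4 hydroxyl; the new carbinol centre is uncontrolled, which does not matter because step 8 oxidises it.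

Step 8
Reactants: 15 1-[(1S,2R,3R)-2-(dimethoxymethyl)-3-hydroxy-1-methyl-3-(propan-2-yl)cyclopentyl]-3-methylbut-2-en-1-ol
Product: 16 1-[(1S,2R,3R)-2-(dimethoxymethyl)-3-hydroxy-1-methyl-3-(propan-2-yl)cyclopentyl]-3-methylbut-2-en-1-one
Conditions: Dess–Martin periodinane (1.5 equiv), CH2Cl2, 0 °C → rt
Reagents that add atoms: none
Why: Dess–Martin oxidation of the secondary allylic alcohol gives the conjugated 3-methylbut-2-enoyl ketone and erases the uncontrolled C10 centre; the tertiary alcohol and the acetal do not react.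

Step 9
Reactants: 16 1-[(1S,2R,3R)-2-(dimethoxymethyl)-3-hydroxy-1-methyl-3-(propan-2-yl)cyclopentyl]-3-methylbut-2-en-1-one
Product: 17 (1R,2R,5S)-2-hydroxy-5-methyl-5-(3-methylbut-2-enoyl)-2-(propan-2-yl)cyclopentane-1-carbaldehyde
Conditions: pyridinium p-toluenesulfonate (0.2 equiv), acetone/H2O 10:1, 40 °C; used directly in step 10
Reagents that add atoms: water, O
Why: Mild acid-catalysed acetal hydrolysis releases the C6 aldehyde last, so that it never meets a nucleophile or an oxidant; the weak acid should neither dehydrate the tertiary β-hydroxyl nor epimerise C5, which lies between two fully substituted carbons.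

Step 10
Reactants: 17 (1R,2R,5S)-2-hydroxy-5-methyl-5-(3-methylbut-2-enoyl)-2-(propan-2-yl)cyclopentane-1-carbaldehyde; 5 trimethylsilyl trifluoromethanesulfonate
Product: 21 (1S,4R,5S,6S)-4,6-dihydroxydauc-8-en-10-one, via trimethylsilyl ether 18 (not isolated), via siloxydiene 19 (not isolated), via bis-silyl cyclisation product 20 (not isolated)
Conditions: TMSOTf (4 equiv), iPr2NEt (5 equiv), CH2Cl2 (0.005 M), −78 → 0 °C; then 1 M aq. HCl, THF, 0 °C → rt
Reagents that add atoms: none
Why: The silyl triflate first caps the C4 hydroxyl (18) and then O-silylates the C10 ketone, whose only acidic hydrogens are on the γ-methyl groups because C1 is quaternary, so the amine gives the 1-siloxybuta-1,3-diene 19; a further silyl triflate activates the aldehyde, the diene terminus C7 adds to C6, and loss of the silyl group from the C10 oxocarbenium returns the enone (20). The closest known reaction type is the one-pot silyl triflate/amine vinylogous Mukaiyama aldol, used here intramolecularly. The seven-membered ring closes 7-exo-trig at the aldehyde with the whole diene inside the ring (7-enolendo), which requires C1 and C8 cis on the C9=C10 enol bond and an s-cis diene, so the C8=C9 alkene can only be cis in the ring. Since enolisation is reversible in the presence of the ammonium triflate, the C9=C10 isomer that cannot reach C6 should drain through the reactive one. C6 is set in the ring-forming transition state: the trans fusion fixes the C10–C1–C5–C6 torsion, C7 approaches anti to C4, and the silylated carbonyl oxygen points outward anti to C1 while the aldehyde hydrogen sits between quaternary C1 and C4, giving the C6–O bond cis to H5 (6S). The step needs γ- over α-attack, secured because α-attack would be a disfavoured 5-enolendo-exo-trig closure, and needs the aldehyde to stay un-enolised, secured by the C5–H being buried between two fully substituted carbons where the bulky amine cannot reach it.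

Step 11
Reactants: 21 (1S,4R,5S,6S)-4,6-dihydroxydauc-8-en-10-one; 22 4-methoxybenzoyl chloride
Product: 23 (1S,4R,5S,6S)-4-hydroxy-10-oxodauc-8-en-6-yl 4-methoxybenzoate
Conditions: 4-methoxybenzoyl chloride (1.5 equiv), pyridine, DMAP (0.2 equiv), CH2Cl2, 0 °C → rt
Reagents that add atoms: 4-methoxybenzoyl chloride, COc1ccc(C(=O)Cl)cc1
Why: DMAP-catalysed acylation esterifies the secondary C6 hydroxyl while the tertiary C4 hydroxyl is too hindered to react, and pyridine is too weak a base to trigger elimination toward a dienone.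

Step 12
Reactants: 23 (1S,4R,5S,6S)-4-hydroxy-10-oxodauc-8-en-6-yl 4-methoxybenzoate
Product: 24 (1S,4R,5S,6S,10R)-4,10-dihydroxydauc-8-en-6-yl 4-methoxybenzoate (target CNP0211568.1)
Conditions: (S)-1-methyl-3,3-diphenyltetrahydro-1H,3H-pyrrolo[1,2-c][1,3,2]oxazaborole (1.0 equiv), catecholborane (3 equiv), toluene, −78 → −40 °C; MeOH quench, carbonate buffer wash
Reagents that add atoms: none
Why: In this Corey–Bakshi–Shibata reduction the (S)-oxazaborolidine should bind the ketone oxygen on the side of the small vinylic C9 and not of quaternary C1, and deliver hydride 1,2 to the face that gives the 10R carbinol (hydroxyl trans to the C1 methyl), under reagent control against the ring's own preference for attack anti to the angular methyl; the ester and the trisubstituted alkene are inert to catecholborane at low temperature.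

Compound list
1 | 3-(hydroxymethyl)cyclopent-2-en-1-one | O=C1C=C(CO)CC1 | starting material
2 | tert-butyl(chloro)diphenylsilane | CC(C)(C)[Si](Cl)(c1ccccc1)c1ccccc1 | starting material
3 | 3-{[tert-butyl(diphenyl)silyl]oxymethyl}cyclopent-2-en-1-one | O=C1C=C(CO[Si](c2ccccc2)(c2ccccc2)C(C)(C)C)CC1 | intermediate
4 | trimethylaluminium | C[Al](C)C | starting material
5 | trimethylsilyl trifluoromethanesulfonate | C[Si](C)(C)OS(=O)(=O)C(F)(F)F | starting material
6 | dimethylaluminium enolate of (S)-3-{[tert-butyl(diphenyl)silyl]oxymethyl}-3-methylcyclopentanone, enol double bond toward C5 (not isolated) | CC(C)(C)[Si](c1ccccc1)(c1ccccc1)OC[C@@]1(C)CCC(O[Al](C)C)=C1 | intermediate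
7 | tert-butyl{[(1S)-1-methyl-3-(trimethylsilyloxy)cyclopent-2-en-1-yl]methoxy}diphenylsilane | CC(C)(C)[Si](c1ccccc1)(c1ccccc1)OC[C@@]1(C)CCC(O[Si](C)(C)C)=C1 | intermediate
8 | trimethyl orthoformate | COC(OC)OC | starting material
9 | (2S,3S)-3-{[tert-butyl(diphenyl)silyl]oxymethyl}-2-(dimethoxymethyl)-3-methylcyclopentan-1-one (acetal cis to the ring methyl) | CC(C)(C)[Si](c1ccccc1)(c1ccccc1)OC[C@@]1(C)CCC(=O)[C@@H]1C(OC)OC | intermediate
10 | isopropylmagnesium chloride | CC(C)[Mg]Cl | starting material
11 | (1R,2R,3S)-3-{[tert-butyl(diphenyl)silyl]oxymethyl}-2-(dimethoxymethyl)-3-methyl-1-(propan-2-yl)cyclopentan-1-ol (hydroxyl cis to the acetal) | CC(C)(C)[Si](c1ccccc1)(c1ccccc1)OC[C@@]1(C)CC[C@@](O)(C(C)C)[C@@H]1C(OC)OC | intermediate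
12 | (1R,2R,3S)-2-(dimethoxymethyl)-3-(hydroxymethyl)-3-methyl-1-(propan-2-yl)cyclopentan-1-ol | OC[C@@]1(C)CC[C@@](O)(C(C)C)[C@@H]1C(OC)OC | intermediate
13 | (1S,2R,3R)-2-(dimethoxymethyl)-3-hydroxy-1-methyl-3-(propan-2-yl)cyclopentane-1-carbaldehyde | O=C[C@@]1(C)CC[C@@](O)(C(C)C)[C@@H]1C(OC)OC | intermediate
14 | (2-methylprop-1-en-1-yl)magnesium bromide | CC(C)=C[Mg]Br | starting material
15 | 1-[(1S,2R,3R)-2-(dimethoxymethyl)-3-hydroxy-1-methyl-3-(propan-2-yl)cyclopentyl]-3-methylbut-2-en-1-ol, both epimers at the carbinol carbon | CC(C)=CC(O)[C@@]1(C)CC[C@@](O)(C(C)C)[C@@H]1C(OC)OC | intermediate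
16 | 1-[(1S,2R,3R)-2-(dimethoxymethyl)-3-hydroxy-1-methyl-3-(propan-2-yl)cyclopentyl]-3-methylbut-2-en-1-one | CC(C)=CC(=O)[C@@]1(C)CC[C@@](O)(C(C)C)[C@@H]1C(OC)OC | intermediate
17 | (1R,2R,5S)-2-hydroxy-5-methyl-5-(3-methylbut-2-enoyl)-2-(propan-2-yl)cyclopentane-1-carbaldehyde (precursor of the key step) | CC(C)=CC(=O)[C@@]1(C)CC[C@@](O)(C(C)C)[C@@H]1C=O | intermediate
18 | (1R,2R,5S)-5-methyl-5-(3-methylbut-2-enoyl)-2-(propan-2-yl)-2-(trimethylsilyloxy)cyclopentane-1-carbaldehyde (not isolated) | CC(C)=CC(=O)[C@@]1(C)CC[C@@](O[Si](C)(C)C)(C(C)C)[C@@H]1C=O | intermediate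
19 | (1R,2R,5S)-5-methyl-5-[(1E)-3-methyl-1-(trimethylsilyloxy)buta-1,3-dien-1-yl]-2-(propan-2-yl)-2-(trimethylsilyloxy)cyclopentane-1-carbaldehyde (not isolated) | C=C(C)/C=C(/O[Si](C)(C)C)[C@@]1(C)CC[C@@](O[Si](C)(C)C)(C(C)C)[C@@H]1C=O | intermediate
20 | (1S,4R,5S,6S)-4,6-bis(trimethylsilyloxy)dauc-8-en-10-one (not isolated) | C[Si](C)(C)O[C@H]1CC(C)=CC(=O)[C@@]2(C)CC[C@@](O[Si](C)(C)C)(C(C)C)[C@H]12 | intermediate
21 | (1S,4R,5S,6S)-4,6-dihydroxydauc-8-en-10-one (trans-fused bicyclic enone, product of the key step) | O[C@H]1CC(C)=CC(=O)[C@@]2(C)CC[C@@](O)(C(C)C)[C@H]12 | intermediate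
22 | 4-methoxybenzoyl chloride | COc1ccc(C(=O)Cl)cc1 | starting material
23 | (1S,4R,5S,6S)-4-hydroxy-10-oxodauc-8-en-6-yl 4-methoxybenzoate | COc1ccc(C(=O)O[C@H]2CC(C)=CC(=O)[C@@]3(C)CC[C@@](O)(C(C)C)[C@H]23)cc1 | intermediate
24 | (1S,4R,5S,6S,10R)-4,10-dihydroxydauc-8-en-6-yl 4-methoxybenzoate | COc1ccc(C(=O)O[C@H]2CC(C)=C[C@@H](O)[C@@]3(C)CC[C@@](O)(C(C)C)[C@H]23)cc1 | target

Total step count: 12. Longest linear sequence: 12 steps (fully linear from 1).

Steps most likely to fail

1. Step 10 (ring closure). Three processes may defeat it: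
- the silyl dienol ether may stay in the C9=C10 geometry that cannot reach C6 if its equilibration is slow;
- soft enolisation of the aldehyde at C5 may be followed by β-elimination of the C4 silyloxy group;
- the product enone may enolise further and lose the C6 silyloxy group.

The fallback forms the same C6–C7 bond by a Lewis-acid carbonyl-ene (Prins-type) cyclisation, which needs no amine and no enol geometry. It sets out from 16 and rejoins at 21. Kinetic deconjugation of 16 (KN(SiMe3)2, THF, −78 °C, then acetic acid at −78 °C) should give 1-[(1S,2R,3R)-2-(dimethoxymethyl)-3-hydroxy-1-methyl-3-(propan-2-yl)cyclopentyl]-3-methylbut-3-en-1-one F1. Acetal hydrolysis as in step 9 then gives (1R,2R,5S)-2-hydroxy-5-methyl-5-(3-methylbut-3-enoyl)-2-(propan-2-yl)cyclopentane-1-carbaldehyde F2. Me2AlCl (3 equiv, CH2Cl2, −78 → 0 °C) should close the ring by attack of the 1,1-disubstituted alkene terminus C7 on the complexed aldehyde, giving (1S,4R,5S,6S)-4,6-dihydroxy-8-methylidenedaucan-10-one F3 and/or 21 directly. DBU in CH2Cl2 moves the exocyclic double bond into conjugation and delivers 21.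

2. Step 12 (C10 reduction). Hydride delivery anti to the angular C1 methyl, the ring's own bias, may outrun the catalyst-controlled pathway, so facial selectivity may be poor or reversed.

The fallback accepts substrate control and then inverts C10. It sets out from 23 and rejoins at 24. Luche reduction (NaBH4, CeCl3·7H2O, MeOH, −40 °C) should give (1S,4R,5S,6S,10S)-4,10-dihydroxydauc-8-en-6-yl 4-methoxybenzoate F4. Mitsunobu esterification (4-nitrobenzoic acid, PPh3, diisopropyl azodicarboxylate, toluene) inverts C10 to (1S,4R,5S,6S,10R)-4-hydroxy-6-(4-methoxybenzoyloxy)dauc-8-en-10-yl 4-nitrobenzoate F5. The electron-poor ester is then cleaved selectively (K2CO3, MeOH, 0 °C) beside the electron-rich anisoate to give 24.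

3. Step 4 (isopropyl addition). Enolisation of the hindered ketone, β-hydride transfer from the isopropyl reagent or base-induced loss of methanol from the β-keto acetal may compete with addition.

The fallback uses a smaller sp2 nucleophile without β-hydrogens and a separate hydrogenation. It sets out from 9 and rejoins at 11. Isopropenylmagnesium bromide with LaCl3·2LiCl (THF, −20 °C) should give (1S,2R,3S)-3-{[tert-butyl(diphenyl)silyl]oxymethyl}-2-(dimethoxymethyl)-3-methyl-1-(prop-1-en-2-yl)cyclopentan-1-ol F6, again by attack anti to the acetal. Hydrogenation of its 1,1-disubstituted alkene (H2, RhCl(PPh3)3, benzene/ethanol) gives 11.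

Further compounds
F1 | step 10 | 1-[(1S,2R,3R)-2-(dimethoxymethyl)-3-hydroxy-1-methyl-3-(propan-2-yl)cyclopentyl]-3-methylbut-3-en-1-one | C=C(C)CC(=O)[C@@]1(C)CC[C@@](O)(C(C)C)[C@@H]1C(OC)OC
F2 | step 10 | (1R,2R,5S)-2-hydroxy-5-methyl-5-(3-methylbut-3-enoyl)-2-(propan-2-yl)cyclopentane-1-carbaldehyde | C=C(C)CC(=O)[C@@]1(C)CC[C@@](O)(C(C)C)[C@@H]1C=O
F3 | step 10 | (1S,4R,5S,6S)-4,6-dihydroxy-8-methylidenedaucan-10-one | O[C@H]1CC(=C)CC(=O)[C@@]2(C)CC[C@@](O)(C(C)C)[C@H]12
F4 | step 12 | (1S,4R,5S,6S,10S)-4,10-dihydroxydauc-8-en-6-yl 4-methoxybenzoate | COc1ccc(C(=O)O[C@H]2CC(C)=C[C@H](O)[C@@]3(C)CC[C@@](O)(C(C)C)[C@H]23)cc1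
F5 | step 12 | (1S,4R,5S,6S,10R)-4-hydroxy-6-(4-methoxybenzoyloxy)dauc-8-en-10-yl 4-nitrobenzoate | COc1ccc(C(=O)O[C@H]2CC(C)=C[C@@H](OC(=O)c4ccc(cc4)[N+](=O)[O-])[C@@]3(C)CC[C@@](O)(C(C)C)[C@H]23)cc1
F6 | step 4 | (1S,2R,3S)-3-{[tert-butyl(diphenyl)silyl]oxymethyl}-2-(dimethoxymethyl)-3-methyl-1-(prop-1-en-2-yl)cyclopentan-1-ol | CC(C)(C)[Si](c1ccccc1)(c1ccccc1)OC[C@@]1(C)CC[C@@](O)(C(C)=C)[C@@H]1C(OC)OC
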